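**Plan**

- Numbering (target): seven-membered ring C1 (O-angelate), C2 (O-2-methylbutanoate), C3 (OH), C4 (quaternary, Me), C5, C6, C11 (CMe2); cyclobutane C4–C5–C6–C7; bridge C7–C8(=O)–C9–C10(Me)–C5. The four-carbon bridge C3–C2–C1–C11 spans the 1,3-positions C4/C6 of the cyclobutane, which is where the central bond of a bicyclobutane lies.
- Retrosynthesis: the two ester C–O bonds and the C2/C3 diol are removed first. C3–C4 and C6–C11 are then cut together, giving tricyclic bicyclobutane ketone 12 and silyl dienol ether 17. 12 is cut at C7–C4/C7–C6 to a cyclopropenyl diazoketone, and that at the cyclopropene to propyne and ethyl diazoacetate.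
- Forward: cyclopropene, then the C10 side chain, then the six-membered ketone ring and the bicyclobutane in one cyclopropanation, then the seven-membered ring by the cycloaddition, then oxidation-level changes and the two esters.
- Stereochemistry: C5 comes from the chiral Rh(II) cyclopropenation catalyst and C10 from an imidazolidinone catalyst. The cage centres C4, C6 and C7 follow from these, because the tether and the C8–C10 bridge leave one face only. C1 comes from CBS reduction, C2/C3 from osmylation anti to O1, the acyl stereocentre from (R)-2-methylbutanoic acid and the Z-alkene from angelic anhydride.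

Key step: step 11

Remark: additions to a bicyclobutane bridgehead normally enter from the rear (concave) side; in 12 that side is closed by the C8–C10 bridge, so the cycloaddition is assumed to occur on the convex face with retention at C4 and C6.

**Route**

Step 1
Reactants: 1 propyne; 2 ethyl diazoacetate
Product: 3 ethyl (1S)-2-methylcycloprop-2-ene-1-carboxylate
Conditions: Rh2(OAc)(DPTI)3 (0.5 mol %, DPTI = 4,5-diphenyl-1-triflylimidazolidin-2-one, antipode that gives 1S), 1 (5 equiv) condensed in CH2Cl2, 0 °C, 2 by syringe pump
Reagents that add atoms: none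
Why: Rh(II)-carbenoid [2+1] cyclopropenation of a terminal alkyne, for which this catalyst class is highly enantioselective; the ligand pocket decides which carbenoid face the alkyne meets and so sets C5.

Step 2
Reactants: 3 ethyl (1S)-2-methylcycloprop-2-ene-1-carboxylate
Product: 5 1-[(1S)-2-methylcycloprop-2-en-1-yl]ethan-1-one, via Weinreb amide 4 (not isolated)
Conditions: MeNH(OMe)·HCl, i-PrMgCl, THF, −20 °C; then MeMgBr, −20 → 0 °C; aq. NH4Cl
Reagents that add atoms: methylmagnesium bromide, C[Mg]Br; N,O-dimethylhydroxylamine hydrochloride, CNOC.Cl (its atoms stay only in 4)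
Why: Weinreb ketone synthesis in one flask, the chelated tetrahedral adduct stopping at the ketone; C5–H is not acidic (its anion would be a cyclopropenyl anion), so the stereocentre is not at risk.

Step 3
Reactants: 5 1-[(1S)-2-methylcycloprop-2-en-1-yl]ethan-1-one
Product: 7 3-[(1S)-2-methylcycloprop-2-en-1-yl]but-2-enal (E/Z mixture), via N-cyclohexyl enimine 6 (not isolated)
Conditions: (EtO)2P(O)CH=CHNH-c-C6H11, NaH, THF, 0 °C → rt; then aq. oxalic acid/Et2O, rt
Reagents that add atoms: diethyl [2-(cyclohexylamino)ethenyl]phosphonate, CCOP(=O)(OCC)C=CNC1CCCCC1; water, O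
Why: Horner–Wadsworth–Emmons formylolefination of a methyl ketone with a weakly basic phosphonate anion, followed by mild imine hydrolysis; the alkene geometry is irrelevant because the next step is stereoconvergent.

Step 4
Reactants: 7 3-[(1S)-2-methylcycloprop-2-en-1-yl]but-2-enal
Product: 8 (3R)-3-[(1S)-2-methylcycloprop-2-en-1-yl]butanal
Conditions: (S)-2-tert-butyl-3-methylimidazolidin-4-one·Cl3CCO2H (20 mol %, antipode that gives 3R), Hantzsch ester (1.2 equiv), CHCl3, −30 °C
Reagents that add atoms: none
Why: iminium-catalysed transfer hydrogenation of a β,β-disubstituted enal, in which E and Z iminium ions interconvert and the catalyst shields one face, so hydride delivery sets C10 under catalyst control and leaves the cyclopropene alone.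

Step 5
Reactants: 8 (3R)-3-[(1S)-2-methylcycloprop-2-en-1-yl]butanal
Product: 9 (3R)-3-[(1S)-2-methylcycloprop-2-en-1-yl]butanoic acid
Conditions: NaClO2, NaH2PO4, 2-methylbut-2-ene (20 equiv), t-BuOH/H2O, 0 °C
Reagents that add atoms: sodium chlorite, [Na+].[O-]Cl=O
Why: Pinnick oxidation under buffered conditions, the large excess of scavenger taking up hypochlorous acid before it can add to the strained alkene; C10 is β to the carbonyl and cannot epimerise.

Step 6
Reactants: 9 (3R)-3-[(1S)-2-methylcycloprop-2-en-1-yl]butanoic acid
Product: 11 (4R)-1-diazo-4-[(1S)-2-methylcycloprop-2-en-1-yl]pentan-2-one, via isobutyl mixed anhydride 10 (not isolated)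
Conditions: i-BuOCOCl, N-methylmorpholine, THF, −15 °C; then CH2N2, Et2O, −15 → 0 °C
Reagents that add atoms: diazomethane, C=[N+]=[N-]; isobutyl chloroformate, CC(C)COC(Cl)=O (its atoms stay only in 10)
Why: C-acylation of diazomethane by a mixed anhydride (first stage of the Arndt–Eistert sequence), which avoids the HCl that an acid chloride route would release onto the cyclopropene.

Step 7
Reactants: 11 (4R)-1-diazo-4-[(1S)-2-methylcycloprop-2-en-1-yl]pentan-2-one
Product: 12 (5R)-1,5-dimethyltricyclo[4.1.0.0(2,7)]heptan-3-one (5-methyl on the side of the unsubstituted bridgehead)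
Conditions: Rh2(OAc)4 (1 mol %), CH2Cl2, 0 °C, slow addition; filtration through basic alumina
Reagents that add atoms: none
Why: intramolecular carbenoid cyclopropanation of the cyclopropene double bond through a six-membered ketone ring, the established way from cyclopropenyl diazoketones to tricyclic bicyclobutyl ketones; the tether reaches only the face that carries the C5 side chain, so the cage configuration follows from C5 and C10.

Step 8
Reactants: 13 isobutyraldehyde; 14 vinylmagnesium bromide
Product: 15 4-methylpent-1-en-3-ol (racemic)
Conditions: THF, 0 °C; aq. NH4Cl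
Reagents that add atoms: none
Why: Grignard 1,2-addition to an aldehyde; the new stereocentre is removed in the next step.

Step 9
Reactants: 15 4-methylpent-1-en-3-ol
Product: 16 4-methylpent-1-en-3-one
Conditions: activated MnO2 (10 equiv), pentane, rt; used as a solution
Reagents that add atoms: none
Why: allylic alcohol oxidation with MnO2, neutral conditions under which the polymerisable vinyl ketone survives.

Step 10
Reactants: 16 4-methylpent-1-en-3-one
Product: 17 tert-butyldimethyl[(4-methylpenta-1,3-dien-3-yl)oxy]silane
Conditions: TBSOTf, Et3N, CH2Cl2, −78 → 0 °C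
Reagents that add atoms: tert-butyldimethylsilyl triflate, CC(C)(C)[Si](C)(C)OS(=O)(=O)C(F)(F)F
Why: soft enolisation and O-silylation of an enone, which can lose a proton only from the isopropyl methine and therefore gives the cross-conjugated dienol ether.

Step 11
Reactants: 12 (5R)-1,5-dimethyltricyclo[4.1.0.0(2,7)]heptan-3-one; 17 tert-butyldimethyl[(4-methylpenta-1,3-dien-3-yl)oxy]silane (1.5 equiv)
Product: 18 tricyclic silyl enol ether (C1–OTBS, C1=C2, C8 ketone; C4-methyl and C6-H on the side of the C8–C10 bridge)
Conditions: Ru(bpz)3(PF6)2 (2 mol %), 2,6-di-tert-butylpyridine (10 mol %), degassed CH2Cl2/MeNO2, 455 nm LEDs, −20 °C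
Reagents that add atoms: none
Why: Proposed new method: the excited catalyst oxidises 17 (the more easily oxidised partner), the enol-ether terminus C11 of the radical cation bonds to the hydrogen-bearing bridgehead C6 on the convex face of 12, the tertiary C4 radical then adds to the vinyl terminus C3 of the silyloxyallyl cation, and electron return from the reduced catalyst or from another molecule of 17 gives neutral 18. The closest known reactions are the strain-release (4π+2σ) cycloadditions of bicyclobutanes with dienes and silyl dienol ethers to bicyclo[4.1.1]octenes and hole-catalysed Diels–Alder reactions. The seven-membered ring closes in the second bond-forming event, a 7-endo-trig attack of the C4 radical on the activated enone carbon C3. The two new stereocentres C4 and C6 are fixed by the C8–C10 bridge, which ties C5 and C7 on the concave face so that a four-carbon bridge can only span the convex face, leaving the C4 methyl and the C6 hydrogen endo. The step needs C11-to-C6/C3-to-C4 regiochemistry and front-side bonding at C6: the first is secured by the C4 methyl (tertiary radical) and the unsubstituted C6, the second by the C9 methylene and the syn C10 methyl, which block the rear trajectory at C6 for the fully substituted C11.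

Step 12
Reactants: 18 tricyclic silyl enol ether
Product: 19 tricyclic enedione (C1 ketone conjugated with C2=C3; C8 ketone)
Conditions: Pd(OAc)2 (1.1 equiv), MeCN, 40 °C
Reagents that add atoms: none
Why: Saegusa–Ito oxidation of a silyl enol ether; the Pd enolate at C2 can only lose hydride from C3 because C11 is quaternary.

Step 13
Reactants: 19 tricyclic enedione
Product: 20 C8 1,3-dioxolane of 19
Conditions: (TMSOCH2)2, TMSOTf (5 mol %), CH2Cl2, −78 → −20 °C
Reagents that add atoms: 1,2-bis(trimethylsilyloxy)ethane, C[Si](C)(C)OCCO[Si](C)(C)C
Why: silyl-triflate-catalysed dioxolane formation, which is selective for a saturated ketone over a conjugated one; the C1 enone is further shielded by the quaternary C11.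

Step 14
Reactants: 20 C8 dioxolane enone
Product: 21 allylic alcohol (C1–OH of R configuration, C2=C3, C8 dioxolane)
Conditions: (S)-2-methyl-CBS-oxazaborolidine (0.3 equiv), BH3·SMe2, THF, −20 °C
Reagents that add atoms: none
Why: CBS reduction gives 1,2-reduction of the enone, and with the quaternary C11 as the large and the alkenyl C2 as the small substituent the (S)-catalyst delivers hydride to the face that gives the 1R alcohol; the cage itself offers almost no facial bias at C1, so reagent control is needed.

Step 15
Reactants: 21 allylic alcohol; 22 angelic anhydride [(2Z)-2-methylbut-2-enoic anhydride]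
Product: 23 C1 angelate of 21
Conditions: LiHMDS, THF, −78 °C; then 22, −78 → 0 °C
Reagents that add atoms: none
Why: acylation of the lithium alkoxide of a hindered secondary alcohol without a nucleophilic amine catalyst, so the Z double bond is not isomerised to the tiglate; the ketal keeps C9 from being enolised.

Step 16
Reactants: 23 C1 angelate, C8 dioxolane
Product: 24 C1 angelate with free C8 ketone (C2=C3)
Conditions: PPTS, acetone/H2O (10:1), 50 °C
Reagents that add atoms: water, O
Why: acid-catalysed ketal hydrolysis (transketalisation to acetone) under conditions mild enough for the allylic ester.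

Step 17
Reactants: 24 C1 angelate, C2=C3, C8 ketone
Product: 25 C1 angelate 2,3-cis-diol (both hydroxyls anti to O1; C8 ketone)
Conditions: K2OsO4·2H2O (5 mol %), NMO, acetone/H2O, rt
Reagents that add atoms: N-methylmorpholine N-oxide, C[N+]1([O-])CCOCC1; water, O
Why: Upjohn syn-dihydroxylation, which attacks the ring alkene anti to the allylic acyloxy group and prefers this isolated alkene over the electron-poor conjugated angelate alkene; this sets C2 and C3.

Step 18
Reactants: 25 C1 angelate 2,3-diol; 26 (2R)-2-methylbutanoic acid
Product: 27 CNP0206299.1 (C1 angelate, C2 (2R)-2-methylbutanoate, C3–OH, C8 ketone)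
Conditions: DCC, DMAP (10 mol %), CH2Cl2, 0 °C
Reagents that add atoms: none
Why: Steglich esterification at the less hindered C2 hydroxyl, the C3 hydroxyl being neopentyl next to the quaternary C4; low temperature and catalytic DMAP protect the α-stereocentre of the acid.

**Compound list**

1 | propyne | CC#C | starting material
2 | ethyl diazoacetate | CCOC(=O)C=[N+]=[N-] | starting material
3 | ethyl (1S)-2-methylcycloprop-2-ene-1-carboxylate | CC1=C[C@@H]1C(=O)OCC | intermediate
4 | (1S)-N-methoxy-N,2-dimethylcycloprop-2-ene-1-carboxamide | CC1=C[C@@H]1C(=O)N(C)OC | intermediate (not isolated)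
5 | 1-[(1S)-2-methylcycloprop-2-en-1-yl]ethan-1-one | CC1=C[C@@H]1C(C)=O | intermediate
6 | N-cyclohexyl-3-[(1S)-2-methylcycloprop-2-en-1-yl]but-2-en-1-imine (E/Z) | CC1=C[C@@H]1C(C)=CC=NC2CCCCC2 | intermediate (not isolated)
7 | 3-[(1S)-2-methylcycloprop-2-en-1-yl]but-2-enal (E/Z) | CC1=C[C@@H]1C(C)=CC=O | intermediate
8 | (3R)-3-[(1S)-2-methylcycloprop-2-en-1-yl]butanal | CC1=C[C@@H]1[C@H](C)CC=O | intermediate
9 | (3R)-3-[(1S)-2-methylcycloprop-2-en-1-yl]butanoic acid | CC1=C[C@@H]1[C@H](C)CC(=O)O | intermediate
10 | mixed anhydride of 9 with isobutyl hydrogen carbonate | CC1=C[C@@H]1[C@H](C)CC(=O)OC(=O)OCC(C)C | intermediate (not isolated)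
11 | (4R)-1-diazo-4-[(1S)-2-methylcycloprop-2-en-1-yl]pentan-2-one | CC1=C[C@@H]1[C@H](C)CC(=O)C=[N+]=[N-] | intermediate
12 | (5R)-1,5-dimethyltricyclo[4.1.0.0(2,7)]heptan-3-one, 5-methyl syn to the unsubstituted bridgehead | C[C@]12[C@@H]3[C@H]1[C@H]2C(=O)C[C@H]3C | intermediate
13 | isobutyraldehyde | CC(C)C=O | starting material
14 | vinylmagnesium bromide | C=C[Mg]Br | starting material
15 | 4-methylpent-1-en-3-ol (racemic) | C=CC(O)C(C)C | intermediate
16 | 4-methylpent-1-en-3-one | C=CC(=O)C(C)C | intermediate
17 | tert-butyldimethyl[(4-methylpenta-1,3-dien-3-yl)oxy]silane | C=CC(O[Si](C)(C)C(C)(C)C)=C(C)C | intermediate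
18 | tricyclic silyl enol ether: C1–OTBS, C1=C2, C8 ketone | CC(C)(C)[Si](C)(C)OC1=CC[C@]2(C)[C@@H]3[C@@H]([C@H]2C(=O)C[C@H]3C)C1(C)C | intermediate
19 | tricyclic enedione: C1 ketone, C2=C3, C8 ketone | O=C1C=C[C@]2(C)[C@@H]3[C@@H]([C@H]2C(=O)C[C@H]3C)C1(C)C | intermediate
20 | 19 with C8 as 1,3-dioxolane | O=C1C=C[C@]2(C)[C@@H]3[C@@H]([C@H]2C4(OCCO4)C[C@H]3C)C1(C)C | intermediate
21 | allylic alcohol: C1–OH (R), C2=C3, C8 dioxolane | O[C@@H]1C=C[C@]2(C)[C@@H]3[C@@H]([C@H]2C4(OCCO4)C[C@H]3C)C1(C)C | intermediate
22 | angelic anhydride [(2Z)-2-methylbut-2-enoic anhydride] | C/C=C(/C)C(=O)OC(=O)/C(C)=C\C | starting material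
23 | C1 angelate, C2=C3, C8 dioxolane | C/C=C(/C)C(=O)O[C@@H]1C=C[C@]2(C)[C@@H]3[C@@H]([C@H]2C4(OCCO4)C[C@H]3C)C1(C)C | intermediate
24 | C1 angelate, C2=C3, C8 ketone | C/C=C(/C)C(=O)O[C@@H]1C=C[C@]2(C)[C@@H]3[C@@H]([C@H]2C(=O)C[C@H]3C)C1(C)C | intermediate
25 | C1 angelate, C2/C3 cis-diol anti to O1, C8 ketone | C/C=C(/C)C(=O)O[C@@H]1[C@@H](O)[C@@H](O)[C@]2(C)[C@@H]3[C@@H]([C@H]2C(=O)C[C@H]3C)C1(C)C | intermediate
26 | (2R)-2-methylbutanoic acid | CC[C@@H](C)C(=O)O | starting material
27 | CNP0206299.1 | C/C=C(/C)C(=O)O[C@@H]1[C@@H](OC(=O)[C@H](C)CC)[C@@H](O)[C@]2(C)[C@@H]3[C@@H]([C@H]2C(=O)C[C@H]3C)C1(C)C | target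

**Count**

Total steps: 18. Longest linear sequence: 15 (steps 1–7 and 11–18).

**Steps most likely to fail**

Step 11. Several processes can stop the sequence at open 1,3-adducts or rearranged hydrocarbons instead of the ring:
- the radical cation may bond through its unhindered CH2 terminus at C4 or from the concave side;
- the hole may pass to 12, which then opens to dienes;
- the radical cation may lose its silyl group.

The fallback sets out from 17 (with 12) and comes back at 19. 17 would be brominated with NBS (THF, −78 °C) to 4-bromo-4-methylpent-1-en-3-one F1. F1 and 12 with Et3B/air (benzene, rt) would then enter a bromine-atom-transfer chain: the α-keto radical, which can bond only through C11, adds to C6; the C4 radical cyclises 7-endo onto the enone; and the C2 radical takes bromine from F1 to give the 2-bromo-1,8-diketone F2. DBU (THF, rt) would eliminate HBr to 19. Atom-transfer addition of α-bromo carbonyl compounds across strained C–C bonds and radical cyclisation onto enones are both established reaction types; no oxidant or silyl group is involved. This fallback still relies on convex-face bonding at C6.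

Step 7. The rhodium may open the cyclopropene to a vinylcarbene (furan or diene products) or isomerise the bicyclobutane as it forms. The fallback sets out from 11 and comes back at 12 without any metal. Kept in the dark in pentane at rt, the diazo group should add as a 1,3-dipole to the strained double bond to give the 1-pyrazoline F3. Direct irradiation (350 nm, −40 °C) would then expel nitrogen and close the C4–C7 bond, the classical photodenitrogenation of 2,3-diazabicyclo[3.1.0]hex-2-enes to bicyclobutanes.

Step 4. The iminium ion carries cationic character next to the cyclopropene and may ring-expand, and catalyst control at C10 may be eroded by the neighbouring C5. The fallback sets out from 3 and comes back at 9, forming the C10–CH3 bond instead of the C10–H bond. DIBAL-H (CH2Cl2, −78 °C) would give (1S)-2-methylcycloprop-2-ene-1-carbaldehyde F4, trapped in the same flask with Ph3P=CHC(O)SEt as the (E)-enethioate F5. Cu-catalysed asymmetric conjugate addition (MeMgBr, CuBr·SMe2, Josiphos antipode for 3R, t-BuOMe, −75 °C) would give the 3R thioester F6, and LiOH/H2O2 (THF/H2O, 0 °C) the acid 9. Steps 2, 3 and 5 are then not needed.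

**Further compounds**

F1 | step 11 | 4-bromo-4-methylpent-1-en-3-one | C=CC(=O)C(C)(C)Br
F2 | step 11 | tricyclic 2-bromo-1,8-diketone (C2 epimers) | O=C1C(Br)C[C@]2(C)[C@@H]3[C@@H]([C@H]2C(=O)C[C@H]3C)C1(C)C
F3 | step 7 | tetracyclic 1-pyrazoline from intramolecular dipolar cycloaddition of 11 | C[C@]12N=N[C@@H]3C(=O)C[C@@H](C)[C@H]1[C@H]23
F4 | step 4 | (1S)-2-methylcycloprop-2-ene-1-carbaldehyde | CC1=C[C@@H]1C=O
F5 | step 4 | S-ethyl (2E)-3-[(1S)-2-methylcycloprop-2-en-1-yl]prop-2-enethioate | CC1=C[C@@H]1/C=C/C(=O)SCC
F6 | step 4 | S-ethyl (3R)-3-[(1S)-2-methylcycloprop-2-en-1-yl]butanethioate | CC1=C[C@@H]1[C@H](C)CC(=O)SCC
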